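**Retrosynthetic overview**
1. Feature: in the cycloheptane ring (C1, C5, C6, C7, C8, C9, C10) the oxygenated C5 and C6 and the branched C7 are followed by the unsubstituted C8–C9 pair. With C5 as ketone and C8=C9 as alkene this is a 2-alkoxy-3-alkylcyclohept-4-enone, the [3,3] product of a 2-(alkoxymethylene)-5-alkenyloxolane (ring O, C5, C1, C10, C9).
2. Endgame from that enone: O1-directed reduction of C5, alkyne C2≡C3 to the C2 ketone, hydrogenation (C8=C9 and both benzyl ethers), C12 oxidation with lactonisation onto O6, angelate, desilylation.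
3. Key disconnection: C6–C7 formed, O–C9 broken. The (Z)-benzyloxymethylene oxolane comes from a cyclic methyl ketal by loss of methanol, and the ketal from an open-chain C5 ketone onto which the C9 carbinol closes.
4. Open chain: C1 by chelation-controlled alkynyl addition, C9/C10 by anti-aldol of a glycerate-derived α-benzoyloxy ethyl ketone with the Roche-derived enal. The C5 carbinol of that ketone steers both steps and is then oxidised away (a 3-oxo-γ-lactone is avoided as C1 electrophile because it would exist as its enol).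
5. Ring order: oxolane (step 14, temporary), cycloheptene by ring expansion (step 16), γ-lactone (step 21).

Key step: step 16

Remark: target locants (ring C1, C5, C6, C7, C8, C9, C10; lactone C11, C12; chain C2, C3, C4) are used for all intermediates, also where systematic numbering would differ.
Assumption: the glycerate-derived benzoate ketone 11 follows the facial preference of lactate-derived α-benzoyloxy ethyl ketones in dicyclohexylboron aldol reactions.

**Step 1**
Reactants: 1 methyl (S)-3-hydroxy-2-methylpropanoate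
Product: 2 methyl (S)-3-(benzyloxy)-2-methylpropanoate
Conditions: BnOC(=NH)CCl3, TfOH (cat.), CH2Cl2/cyclohexane, 0 °C → rt
Reagents that add atoms: benzyl 2,2,2-trichloroacetimidate, ClC(Cl)(Cl)C(=N)OCc1ccccc1
Why: Acid-catalysed O-benzylation with the trichloroacetimidate avoids base, so the enolisable α-stereocentre (later C11) should be kept.

**Step 2**
Reactants: 2 methyl (S)-3-(benzyloxy)-2-methylpropanoate
Product: 3 (S)-3-(benzyloxy)-2-methylpropanal
Conditions: iBu2AlH, CH2Cl2, −78 °C
Reagents that add atoms: none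
Why: Low-temperature half-reduction of the ester should stop at the aluminium hemiacetal and release the aldehyde on work-up; it is used crude to avoid epimerisation.

**Step 3**
Reactants: 3 (S)-3-(benzyloxy)-2-methylpropanal
Product: 4 (R,E)-5-(benzyloxy)-4-methylpent-2-enal
Conditions: Ph3P=CHCHO, PhMe, 80 °C
Reagents that add atoms: (triphenylphosphoranylidene)acetaldehyde, O=CC=P(c1ccccc1)(c1ccccc1)c1ccccc1
Why: Wittig olefination with the stabilised formylmethylene ylide should give the (E)-enal (C9, C8, C7) under conditions too weakly basic to epimerise C11.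

**Step 4**
Reactants: 5 (R)-but-3-yn-2-ol
Product: 6 (R)-tert-butyl(but-3-yn-2-yloxy)dimethylsilane
Conditions: TBSCl, imidazole, DMF, rt
Reagents that add atoms: tert-butyldimethylsilyl chloride, CC(C)(C)[Si](C)(C)Cl
Why: Standard silylation of the secondary propargylic alcohol; the C4 stereocentre comes from the chiral pool.

**Step 5**
Reactants: 7 methyl (R)-oxirane-2-carboxylate
Product: 8 methyl (R)-3-(benzyloxy)-2-hydroxypropanoate
Conditions: BnOH, BF3·OEt2 (cat.), CH2Cl2, 0 °C → rt
Reagents that add atoms: benzyl alcohol, OCc1ccccc1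
Why: Lewis-acid-catalysed SN2 opening of the glycidic ester at the terminal carbon leaves the carbinol stereocentre untouched.

**Step 6**
Reactants: 8 methyl (R)-3-(benzyloxy)-2-hydroxypropanoate
Product: 9 (R)-3-(benzyloxy)-2-hydroxy-N-methoxy-N-methylpropanamide
Conditions: MeNH(OMe)·HCl, iPrMgCl, THF, −20 → 0 °C
Reagents that add atoms: N,O-dimethylhydroxylamine hydrochloride, CNOC.Cl
Why: Aminolysis of the ester by the magnesium amide (Weinreb amide formation) works on unprotected α-hydroxy esters.

**Step 7**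
Reactants: 9 (R)-3-(benzyloxy)-2-hydroxy-N-methoxy-N-methylpropanamide
Product: 10 (R)-1-(benzyloxy)-2-hydroxypentan-3-one
Conditions: EtMgBr, THF, 0 °C
Reagents that add atoms: ethylmagnesium bromide, CC[Mg]Br
Why: Weinreb ketone synthesis; the chelated tetrahedral intermediate prevents over-addition.

**Step 8**
Reactants: 10 (R)-1-(benzyloxy)-2-hydroxypentan-3-one
Product: 11 (R)-1-(benzyloxy)-3-oxopentan-2-yl benzoate
Conditions: Bz2O, DMAP (cat.), iPr2NEt, CH2Cl2, rt
Reagents that add atoms: benzoic anhydride, O=C(OC(=O)c1ccccc1)c1ccccc1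
Why: DMAP-catalysed benzoylation gives the α-benzoyloxy ethyl ketone needed for (E)-selective enolisation and facial control in the aldol step.

**Step 9**
Reactants: 11 (R)-1-(benzyloxy)-3-oxopentan-2-yl benzoate; 4 (R,E)-5-(benzyloxy)-4-methylpent-2-enal
Product: 13 (2R,4S,5S,6E,8R)-1,9-bis(benzyloxy)-5-hydroxy-4,8-dimethyl-3-oxonon-6-en-2-yl benzoate, via (E)-dicyclohexylboron enolate 12 (not isolated)
Conditions: c-Hex2BCl, Me2NEt, Et2O, −78 → 0 °C; then 4, −78 → −25 °C; then H2O2, MeOH, pH 7 buffer, 0 °C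
Reagents that add atoms: none
Why: Paterson anti-aldol: the (E)-enol borinate reacts through a chair Zimmerman–Traxler transition state to give the 9,10-anti relationship, and the (5R)-benzoyloxy centre (its hydrogen eclipsing the enolate double bond, the benzoate turned toward the aldehyde) selects the enolate face, which should set 10S and 9S.

**Step 10**
Reactants: 13 anti-aldol adduct
Product: 14 (2R,4S,5S,6E,8R)-1,9-bis(benzyloxy)-4,8-dimethyl-3-oxo-5-(triethylsilyloxy)non-6-en-2-yl benzoate
Conditions: TESOTf, 2,6-lutidine, CH2Cl2, −78 °C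
Reagents that add atoms: triethylsilyl trifluoromethanesulfonate, CC[Si](CC)(CC)OS(=O)(=O)C(F)(F)F
Why: Silyl triflate silylation of the C9 carbinol blocks retro-aldol and keeps O9 distinct from the later C5 and C1 hydroxyls.

**Step 11**
Reactants: 14 triethylsilyl ether
Product: 15 (2R,4S,5S,6E,8R)-1,9-bis(benzyloxy)-2-hydroxy-4,8-dimethyl-5-(triethylsilyloxy)non-6-en-3-one
Conditions: K2CO3 (cat.), MeOH, 0 °C
Reagents that add atoms: none
Why: Base-catalysed transesterification cleaves the activated α-acyloxy ketone ester quickly at low temperature and frees the C5 carbinol as a chelating group.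

**Step 12**
Reactants: 15 α-hydroxy ketone; 6 (R)-tert-butyl(but-3-yn-2-yloxy)dimethylsilane
Product: 17 (2R,3R,4S,5S,6E,8R)-1,9-bis(benzyloxy)-3-[(R)-3-(tert-butyldimethylsilyloxy)but-1-yn-1-yl]-4,8-dimethyl-5-(triethylsilyloxy)non-6-ene-2,3-diol, via alkynylmagnesium bromide 16 (not isolated)
Conditions: 6, EtMgBr, THF, 0 °C → rt; then 15, THF, −78 → 0 °C; aq. NH4Cl
Reagents that add atoms: none
Why: Cram-chelate-controlled Grignard addition: magnesium bridges the C5 alkoxide and the C1 carbonyl and the alkynyl group enters from the side of the C5 hydrogen, which should set 1R; Felkin–Anh control from the C10 centre points the same way.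

**Step 13**
Reactants: 17 diol
Product: 18 (3R,4S,5S,6E,8R)-1,9-bis(benzyloxy)-3-[(R)-3-(tert-butyldimethylsilyloxy)but-1-yn-1-yl]-3-hydroxy-4,8-dimethyl-5-(triethylsilyloxy)non-6-en-2-one
Conditions: Dess–Martin periodinane, NaHCO3, CH2Cl2, 0 °C → rt
Reagents that add atoms: none
Why: Dess–Martin oxidation takes the secondary C5 carbinol to the ketone, erasing the controller stereocentre; the tertiary C1 carbinol cannot be oxidised.

**Step 14**
Reactants: 18 α-hydroxy ketone
Product: 20 (3R,4S,5S)-2-(benzyloxymethyl)-5-[(1E,3R)-4-(benzyloxy)-3-methylbut-1-en-1-yl]-3-[(R)-3-(tert-butyldimethylsilyloxy)but-1-yn-1-yl]-2-methoxy-4-methyloxolan-3-ol as a mixture at the ketal carbon, via cyclic hemiketal 19 (not isolated)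
Conditions: PPTS (cat.), MeOH, rt → 40 °C
Reagents that add atoms: methanol, CO
Why: Acid methanolysis removes the triethylsilyl ether, O9 closes onto the C5 ketone (5-exo-trig), and Fischer-type ketalisation, as for a ketose giving its methyl furanoside, fixes the oxolane as the methyl ketal.

**Step 15**
Reactants: 20 cyclic methyl ketal
Product: 21 (2Z,3R,4S,5S)-2-[(benzyloxy)methylidene]-5-[(1E,3R)-4-(benzyloxy)-3-methylbut-1-en-1-yl]-3-[(R)-3-(tert-butyldimethylsilyloxy)but-1-yn-1-yl]-4-methyl-3-(trimethylsilyloxy)oxolane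
Conditions: TMSOTf, iPr2NEt, CH2Cl2, −20 → 0 °C; Et3N-treated silica
Reagents that add atoms: trimethylsilyl trifluoromethanesulfonate, C[Si](C)(C)OS(=O)(=O)C(F)(F)F
Why: Gassman-type ketal-to-enol-ether conversion: the silyl triflate ionises the exocyclic methoxy group, the amine removes a C6 proton (the only α-hydrogens, as C1 is quaternary), the benzyloxy group should turn away from C1 to give the (Z)-enol ether, and the C1 carbinol is silylated in the same operation.

**Step 16**
Reactants: 21 (Z)-benzyloxymethylidene oxolane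
Product: 22 (2R,3S,6S,7R)-7-(benzyloxy)-6-[(R)-1-(benzyloxy)propan-2-yl]-2-[(R)-3-(tert-butyldimethylsilyloxy)but-1-yn-1-yl]-3-methyl-2-(trimethylsilyloxy)cyclohept-4-en-1-one (target locants: C5 ketone, 6-OBn, C8=C9; 1R,6R,7S,10S)
Conditions: PhMe (dilute, degassed), iPr2NEt (cat.), base-washed sealed tube, 170 °C
Reagents that add atoms: none
Why: Thermal [3,3]-sigmatropic (aliphatic Claisen) shift of the allyl vinyl ether C6=C5–O–C9–C8=C7 held in the oxolane: C6–C7 forms, O–C9 breaks, C5 becomes the ketone and C8=C9 the ring alkene; the closest known reaction type is the Claisen ring expansion of 2-methylene- and 2-alkylidene-5-vinyltetrahydrofurans to cyclohept-4-enones. The carbocycle (C5, C6, C7, C8, C9, C10, C1) closes by C–C bond formation inside a bridged bicyclo[3.2.1]-type array in which C1–C10 spans C5 and C9 of the six-atom pericyclic ring. Only the chair form of this array places C7 and C10 cis on the new C8=C9 bond, so the boat is excluded by the ring and one diastereomeric pathway remains. C6 is set by the (Z)-enol ether geometry and by bonding on the face of C5=C6 that carries the C9 side chain (9S), which should give 6R. C7 is set by the (E)-alkene (C11 pseudo-equatorial) on the same face, which should give 7S, while C9 is consumed. The step needs the concerted shift to outrun ionisation of the allylic C9–O bond and enol ether isomerisation; acid-free conditions, amine buffering and the silylated C1 carbinol are meant to secure this.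

**Step 17**
Reactants: 22 cycloheptenone
Product: 23 1-hydroxy ketone: 22 with the C1 trimethylsilyl ether cleaved (1R,6R,7S,10S)
Conditions: citric acid, MeOH, rt
Reagents that add atoms: none
Why: Mild acid methanolysis removes the tertiary trimethylsilyl ether while the secondary TBS ether and the α-benzyloxy ketone should stay intact.

**Step 18**
Reactants: 23 1-hydroxy ketone
Product: 24 1,5-diol: (5S)-carbinol of 23, with 6-OBn, C8=C9, the alkyne and the C4 TBS ether unchanged
Conditions: Me4NBH(OAc)3, MeCN/AcOH, −20 °C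
Reagents that add atoms: none
Why: Evans–Saksena hydroxyl-directed reduction: the C1 carbinol exchanges onto boron and delivers hydride intramolecularly to the O1 face of the C5 ketone, which should give the 1,5-trans diol (5S); ketones without a neighbouring hydroxyl are not reduced by this reagent.

**Step 19**
Reactants: 24 1,5-diol
Product: 26 C2 ketone: 1,5-dihydroxy-6-OBn cycloheptene with the 1-[(R)-3-(tert-butyldimethylsilyloxy)butanoyl] side chain (1S,4R,5S,6R,7S,10S,11R), via 2-(triethoxysilyl)alkene 25 (not isolated)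
Conditions: [Cp*RuCl]4 (cat.), (EtO)3SiH, CH2Cl2, rt; then KF, KHCO3, H2O2, THF/MeOH, rt
Reagents that add atoms: hydrogen peroxide, OO
Why: Hydroxyl-directed ruthenium-catalysed trans-hydrosilylation should place silicon on C2, the alkyne carbon proximal to the free C1 carbinol (the C4 oxygen is silylated and cannot direct), and Tamao–Fleming oxidation of the alkenylsilane then gives the C2 ketone with C3 as CH2.

**Step 20**
Reactants: 26 C2 ketone
Product: 27 tetraol: C8–C9 saturated, 6-OH and 12-OH free, C4 TBS ether kept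
Conditions: H2 (1 atm), Pd(OH)2/C, EtOAc/EtOH, rt
Reagents that add atoms: none
Why: Heterogeneous hydrogenation saturates the cis ring alkene and hydrogenolyses both benzyl ethers in one operation; it is placed after the alkyne has been converted and before the angelate exists.

**Step 21**
Reactants: 27 tetraol
Product: 28 cis-fused γ-lactone with free 5-OH and 1-OH (C4 TBS ether)
Conditions: TEMPO (cat.), PhI(OAc)2, CH2Cl2, rt
Reagents that add atoms: none
Why: TEMPO/PhI(OAc)2 oxidative lactonisation: the primary C12 carbinol is oxidised selectively, the aldehyde is trapped by the cis O6 as a five-membered lactol (5-exo-trig) and oxidised on to the lactone; O5 is trans to the side chain and cannot bridge.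

**Step 22**
Reactants: 28 hydroxy lactone
Product: 29 5-O-angelate of 28 (C4 TBS ether)
Conditions: angelic acid, 2,4,6-trichlorobenzoyl chloride, Et3N, PhMe, rt; then 28, 80 °C
Reagents that add atoms: (Z)-2-methylbut-2-enoic acid, C/C=C(/C)C(=O)O
Why: Yamaguchi-type acylation with the preformed mixed anhydride and no nucleophilic catalyst is the standard way to make angelates without Z to E isomerisation; only the secondary C5 carbinol should react, the tertiary C1 carbinol being inert.

**Step 23**
Reactants: 29 silyl ether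
Product: 30 target CNP0321985.1 (1S,4R,5S,6R,7S,10S,11R)
Conditions: HF·pyridine, pyridine, THF, 0 °C → rt
Reagents that add atoms: none
Why: Buffered fluoride desilylation frees the C4 carbinol under conditions mild enough for the angelate, the lactone and the β-hydroxy ketone.

**Compound list**
1 | methyl (S)-3-hydroxy-2-methylpropanoate | COC(=O)[C@@H](C)CO | starting material
2 | methyl (S)-3-(benzyloxy)-2-methylpropanoate | COC(=O)[C@@H](C)COCc1ccccc1 | intermediate
3 | (S)-3-(benzyloxy)-2-methylpropanal | O=C[C@@H](C)COCc1ccccc1 | intermediate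
4 | (R,E)-5-(benzyloxy)-4-methylpent-2-enal | O=C/C=C/[C@@H](C)COCc1ccccc1 | intermediate
5 | (R)-but-3-yn-2-ol | C[C@@H](O)C#C | starting material
6 | (R)-tert-butyl(but-3-yn-2-yloxy)dimethylsilane | C[C@@H](O[Si](C)(C)C(C)(C)C)C#C | intermediate
7 | methyl (R)-oxirane-2-carboxylate (methyl (R)-glycidate) | COC(=O)[C@H]1CO1 | starting material
8 | methyl (R)-3-(benzyloxy)-2-hydroxypropanoate | COC(=O)[C@H](O)COCc1ccccc1 | intermediate
9 | (R)-3-(benzyloxy)-2-hydroxy-N-methoxy-N-methylpropanamide | CON(C)C(=O)[C@H](O)COCc1ccccc1 | intermediate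
10 | (R)-1-(benzyloxy)-2-hydroxypentan-3-one | CCC(=O)[C@H](O)COCc1ccccc1 | intermediate
11 | (R)-1-(benzyloxy)-3-oxopentan-2-yl benzoate | CCC(=O)[C@H](OC(=O)c1ccccc1)COCc1ccccc1 | intermediate
12 | (R,E)-1-(benzyloxy)-3-[(dicyclohexylboranyl)oxy]pent-3-en-2-yl benzoate (boron enolate, not isolated) | C/C=C(/OB(C1CCCCC1)C1CCCCC1)[C@H](OC(=O)c1ccccc1)COCc1ccccc1 | intermediate
13 | (2R,4S,5S,6E,8R)-1,9-bis(benzyloxy)-5-hydroxy-4,8-dimethyl-3-oxonon-6-en-2-yl benzoate | O=C([C@H](OC(=O)c1ccccc1)COCc1ccccc1)[C@@H](C)[C@@H](O)/C=C/[C@@H](C)COCc1ccccc1 | intermediate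
14 | (2R,4S,5S,6E,8R)-1,9-bis(benzyloxy)-4,8-dimethyl-3-oxo-5-(triethylsilyloxy)non-6-en-2-yl benzoate | O=C([C@H](OC(=O)c1ccccc1)COCc1ccccc1)[C@@H](C)[C@@H](O[Si](CC)(CC)CC)/C=C/[C@@H](C)COCc1ccccc1 | intermediate
15 | (2R,4S,5S,6E,8R)-1,9-bis(benzyloxy)-2-hydroxy-4,8-dimethyl-5-(triethylsilyloxy)non-6-en-3-one | O=C([C@H](O)COCc1ccccc1)[C@@H](C)[C@@H](O[Si](CC)(CC)CC)/C=C/[C@@H](C)COCc1ccccc1 | intermediate
16 | [(R)-3-(tert-butyldimethylsilyloxy)but-1-yn-1-yl]magnesium bromide (not isolated) | C[C@@H](O[Si](C)(C)C(C)(C)C)C#C[Mg]Br | intermediate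
17 | (2R,3R,4S,5S,6E,8R)-1,9-bis(benzyloxy)-3-[(R)-3-(tert-butyldimethylsilyloxy)but-1-yn-1-yl]-4,8-dimethyl-5-(triethylsilyloxy)non-6-ene-2,3-diol | O[C@H](COCc1ccccc1)[C@](O)(C#C[C@@H](C)O[Si](C)(C)C(C)(C)C)[C@@H](C)[C@@H](O[Si](CC)(CC)CC)/C=C/[C@@H](C)COCc1ccccc1 | intermediate
18 | (3R,4S,5S,6E,8R)-1,9-bis(benzyloxy)-3-[(R)-3-(tert-butyldimethylsilyloxy)but-1-yn-1-yl]-3-hydroxy-4,8-dimethyl-5-(triethylsilyloxy)non-6-en-2-one | O=C(COCc1ccccc1)[C@](O)(C#C[C@@H](C)O[Si](C)(C)C(C)(C)C)[C@@H](C)[C@@H](O[Si](CC)(CC)CC)/C=C/[C@@H](C)COCc1ccccc1 | intermediate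
19 | (3R,4S,5S)-2-(benzyloxymethyl)-5-[(1E,3R)-4-(benzyloxy)-3-methylbut-1-en-1-yl]-3-[(R)-3-(tert-butyldimethylsilyloxy)but-1-yn-1-yl]-4-methyloxolane-2,3-diol (cyclic hemiketal, not isolated, mixture at the hemiketal carbon) | OC1(COCc2ccccc2)O[C@@H](/C=C/[C@@H](C)COCc2ccccc2)[C@H](C)[C@@]1(O)C#C[C@@H](C)O[Si](C)(C)C(C)(C)C | intermediate
20 | (3R,4S,5S)-2-(benzyloxymethyl)-5-[(1E,3R)-4-(benzyloxy)-3-methylbut-1-en-1-yl]-3-[(R)-3-(tert-butyldimethylsilyloxy)but-1-yn-1-yl]-2-methoxy-4-methyloxolan-3-ol (mixture at the ketal carbon) | COC1(COCc2ccccc2)O[C@@H](/C=C/[C@@H](C)COCc2ccccc2)[C@H](C)[C@@]1(O)C#C[C@@H](C)O[Si](C)(C)C(C)(C)C | intermediate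
21 | (2Z,3R,4S,5S)-2-[(benzyloxy)methylidene]-5-[(1E,3R)-4-(benzyloxy)-3-methylbut-1-en-1-yl]-3-[(R)-3-(tert-butyldimethylsilyloxy)but-1-yn-1-yl]-4-methyl-3-(trimethylsilyloxy)oxolane | c1ccccc1CO/C=C2\O[C@@H](/C=C/[C@@H](C)COCc3ccccc3)[C@H](C)[C@@]2(O[Si](C)(C)C)C#C[C@@H](C)O[Si](C)(C)C(C)(C)C | intermediate
22 | (2R,3S,6S,7R)-7-(benzyloxy)-6-[(R)-1-(benzyloxy)propan-2-yl]-2-[(R)-3-(tert-butyldimethylsilyloxy)but-1-yn-1-yl]-3-methyl-2-(trimethylsilyloxy)cyclohept-4-en-1-one | O=C1[C@H](OCc2ccccc2)[C@H]([C@@H](C)COCc2ccccc2)C=C[C@H](C)[C@@]1(O[Si](C)(C)C)C#C[C@@H](C)O[Si](C)(C)C(C)(C)C | intermediate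
23 | (2R,3S,6S,7R)-7-(benzyloxy)-6-[(R)-1-(benzyloxy)propan-2-yl]-2-[(R)-3-(tert-butyldimethylsilyloxy)but-1-yn-1-yl]-2-hydroxy-3-methylcyclohept-4-en-1-one | O=C1[C@H](OCc2ccccc2)[C@H]([C@@H](C)COCc2ccccc2)C=C[C@H](C)[C@@]1(O)C#C[C@@H](C)O[Si](C)(C)C(C)(C)C | intermediate
24 | 1,5-diol of 23 (target locants 1R,4R,5S,6R,7S,10S,11R): 6-OBn, 12-OBn, C8=C9, 1-alkynyl, 4-OTBS | O[C@H]1[C@H](OCc2ccccc2)[C@H]([C@@H](C)COCc2ccccc2)C=C[C@H](C)[C@@]1(O)C#C[C@@H](C)O[Si](C)(C)C(C)(C)C | intermediate
25 | 24 with the alkyne as the C2-triethoxysilyl alkene (silicon cis to C4, C1 trans to C4; not isolated) | O[C@H]1[C@H](OCc2ccccc2)[C@H]([C@@H](C)COCc2ccccc2)C=C[C@H](C)[C@@]1(O)/C([Si](OCC)(OCC)OCC)=C/[C@@H](C)O[Si](C)(C)C(C)(C)C | intermediate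
26 | C2 ketone (1S,4R,5S,6R,7S,10S,11R): 1,5-dihydroxy, 6-OBn, 12-OBn, C8=C9, 4-OTBS | O[C@H]1[C@H](OCc2ccccc2)[C@H]([C@@H](C)COCc2ccccc2)C=C[C@H](C)[C@@]1(O)C(=O)C[C@@H](C)O[Si](C)(C)C(C)(C)C | intermediate
27 | saturated tetraol (1,5,6,12-tetrahydroxy, C2 ketone, 4-OTBS) | O[C@H]1[C@H](O)[C@H]([C@@H](C)CO)CC[C@H](C)[C@@]1(O)C(=O)C[C@@H](C)O[Si](C)(C)C(C)(C)C | intermediate
28 | cis-fused 12,6-lactone with 1-OH and 5-OH free, 4-OTBS | O[C@H]1[C@@H]2OC(=O)[C@H](C)[C@@H]2CC[C@H](C)[C@@]1(O)C(=O)C[C@@H](C)O[Si](C)(C)C(C)(C)C | intermediate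
29 | 5-O-angelate of 28 (4-OTBS) | C/C=C(/C)C(=O)O[C@H]1[C@@H]2OC(=O)[C@H](C)[C@@H]2CC[C@H](C)[C@@]1(O)C(=O)C[C@@H](C)O[Si](C)(C)C(C)(C)C | intermediate
30 | CNP0321985.1 (1S,4R,5S,6R,7S,10S,11R) | C/C=C(/C)C(=O)O[C@H]1[C@@H]2OC(=O)[C@H](C)[C@@H]2CC[C@H](C)[C@@]1(O)C(=O)C[C@@H](C)O | target

**Total step count:** 23
**Longest linear sequence:** 19 steps (7 → 30: steps 5–8, then 9–23)

**Three steps most likely to fail**

1. Step 16 (ring expansion). The concerted shift may be slower than ionisation of the allylic C9–O bond or thermal isomerisation of the enol ether. The benzyloxy group must sit pseudo-axial in the only accessible chair array, and C6–C7 joins two substituted carbons. This would erode the C6 configuration or divert material to the 1,3-shift product. Fallback: the neutral thermal shift is replaced by a Lewis-acid-anchored rearrangement–reduction. It sets out from 21: K2CO3 in MeOH removes the trimethylsilyl group to give (2Z,3R,4S,5S)-2-[(benzyloxy)methylidene]-5-[(1E,3R)-4-(benzyloxy)-3-methylbut-1-en-1-yl]-3-[(R)-3-(tert-butyldimethylsilyloxy)but-1-yn-1-yl]-4-methyloxolan-3-ol F1. Excess iBu3Al in CH2Cl2 (−78 °C → rt) should then bind O1 as the aluminium alkoxide, promote the O-to-C transposition at low temperature and reduce the new C5 carbonyl by β-hydride transfer from the O1-bound aluminium on the O1 face. This is the aluminium-promoted reductive Claisen ring expansion known for 2-methylene-6-vinyltetrahydropyrans. It bypasses 22 and 23 and comes back to the route at diol 24.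

2. Step 19 (alkyne to C2 ketone). Silicon may be delivered to C3 instead of C2 if hydroxyl direction is lost at the hindered quaternary C1 carbinol, and the acyloin formed may be cleaved by basic peroxide. Fallback: the oxygen is delivered to C2 through a tether instead of through silicon. It sets out from 24: AgOAc (cat.), DBU and CO2 (1 atm) in MeCN convert the tertiary propargylic carbinol to its carbonate, which adds 5-exo-dig across the alkyne to give the spiro (Z)-alkylidene cyclic carbonate F2 (4-alkylidene-1,3-dioxolan-2-one on C1, enol oxygen on C2). Hydrolysis with K2CO3 in aqueous MeOH releases the enol, which tautomerises to the ketone, and the sequence comes back at 26.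

3. Step 22 (angelate). Acylation of the C5 carbinol, flanked by the quaternary C1 and the lactone-bearing C6, may be too slow, so that Z to E isomerisation of the mixed anhydride (tiglate formation) or base-induced loss of the β-silyloxy group competes. Fallback: the Z-alkene is built on the ester instead of being carried in the acyl donor. It sets out from 28: acylation with 2-[bis(2,2,2-trifluoroethoxy)phosphoryl]propanoic acid (DCC, DMAP, CH2Cl2) gives the C5 2-[bis(2,2,2-trifluoroethoxy)phosphoryl]propanoate F3. Still–Gennari olefination (KN(SiMe3)2, 18-crown-6, acetaldehyde, THF, −78 °C) should then give the (Z)-2-methylbut-2-enoate, and the sequence comes back at 29.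

**Further compounds**
F1 | step 16 | (2Z,3R,4S,5S)-2-[(benzyloxy)methylidene]-5-[(1E,3R)-4-(benzyloxy)-3-methylbut-1-en-1-yl]-3-[(R)-3-(tert-butyldimethylsilyloxy)but-1-yn-1-yl]-4-methyloxolan-3-ol | c1ccccc1CO/C=C2\O[C@@H](/C=C/[C@@H](C)COCc3ccccc3)[C@H](C)[C@@]2(O)C#C[C@@H](C)O[Si](C)(C)C(C)(C)C
F2 | step 19 | spiro (Z)-alkylidene cyclic carbonate of 24 (O1 and the C2 enol oxygen bridged by C=O; exocyclic C2=C3 bearing the C4 silyloxyethyl group) | O[C@H]1[C@H](OCc2ccccc2)[C@H]([C@@H](C)COCc2ccccc2)C=C[C@H](C)[C@]13OC(=O)O/C3=C\[C@@H](C)O[Si](C)(C)C(C)(C)C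
F3 | step 22 | C5 2-[bis(2,2,2-trifluoroethoxy)phosphoryl]propanoate of 28 (mixture at the phosphonate α-carbon) | CC(C(=O)O[C@H]1[C@@H]2OC(=O)[C@H](C)[C@@H]2CC[C@H](C)[C@@]1(O)C(=O)C[C@@H](C)O[Si](C)(C)C(C)(C)C)P(=O)(OCC(F)(F)F)OCC(F)(F)F
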